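**Retrosynthetic overview**
- Last bonds: the ester C–O bond (Steglich coupling of the allylic alcohol with bis-silylated caffeic acid) and the exocyclic C=CH2 (Wittig on the cyclopentanone).
- Cyclohexene functionality: the ring methyl comes from an enol triflate and the carbinol from a Rubottom oxidation; both ring stereocentres come from chiral-base desymmetrisation of a symmetric 4-methyl-4-cyclopentylcyclohexanone.
- Six-membered ring: Robinson annulation (intermolecular Michael, then aldol) of an α-branched aldehyde with methyl vinyl ketone, which creates the second quaternary carbon.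
- Key bond (the C–C link between the two future quaternary carbons): intermolecular asymmetric Michael addition of the (S)-1-phenylethylamine imine of 2-methylcyclopentanone to (E)-1-nitropropene, followed by a Nef reaction.
- Ring order: the cyclopentane is bought as 2-methylcyclopentanone; the cyclohexane ring is formed second (step 7).

Assumption: the arm selectivity of the chiral lithium amide in step 9 is taken to follow that known for 4-tert-butylcyclohexanone; the antipodal (S,S)-amide would be used if the opposite arm were favoured.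

**Route**

Step 1
Reactants: 1 nitromethane; 2 acetaldehyde
Product: 3 1-nitropropan-2-ol (racemic)
Conditions: NaOH (cat.), MeOH/H2O, excess 1, 0 °C → rt
Reagents that add atoms: none
Why: Henry (nitroaldol) addition of the nitronate of nitromethane to acetaldehyde is clean with catalytic base and excess nitromethane, and the racemic carbinol centre is lost in the next step.

Step 2
Reactants: 3 1-nitropropan-2-ol
Product: 5 (E)-1-nitroprop-1-ene, via mesylate 4 (not isolated)
Conditions: MsCl, Et3N, CH2Cl2, 0 °C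
Reagents that add atoms: none
Why: Mesylation followed by E1cB elimination across the acidic nitro-bearing carbon gives the conjugated nitroalkene, the E isomer being strongly favoured.

Step 3
Reactants: 6 2-methylcyclopentan-1-one (racemic); 7 (S)-1-phenylethan-1-amine
Product: 8 (1S)-N-(2-methylcyclopentylidene)-1-phenylethan-1-amine
Conditions: TsOH (cat.), toluene, reflux, Dean–Stark
Reagents that add atoms: none
Why: Acid-catalysed imine condensation with azeotropic water removal gives the imine, which equilibrates with its secondary enamine tautomers so that the racemic ring stereocentre is of no consequence.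

Step 4
Reactants: 8 (1S)-N-(2-methylcyclopentylidene)-1-phenylethan-1-amine; 5 (E)-1-nitroprop-1-ene
Product: 10 (2R)-2-methyl-2-(1-nitropropan-2-yl)cyclopentan-1-one, via adduct imine 9 (not isolated)
Conditions: THF, −20 °C → rt; then 20% aq AcOH, rt
Reagents that add atoms: water, O
Why: d'Angelo-type asymmetric Michael addition, in which the more substituted secondary enamine tautomer adds to the nitroalkene through a compact chair-like transition state with internal N–H transfer on the face away from the phenyl group of the (S)-auxiliary, fixes the quaternary carbon as R (about 90% ee), while the side-chain CH centre forms as a mixture that is erased in steps 7 and 8, and mild aqueous acid then hydrolyses the imine.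

Step 5
Reactants: 10 (2R)-2-methyl-2-(1-nitropropan-2-yl)cyclopentan-1-one
Product: 11 (6R)-6-methyl-6-(1-nitropropan-2-yl)-1,4-dioxaspiro[4.4]nonane
Conditions: Me3SiOCH2CH2OSiMe3, Me3SiOTf (cat.), CH2Cl2, −78 → 0 °C
Reagents that add atoms: 1,2-bis(trimethylsilyloxy)ethane, C[Si](C)(C)OCCO[Si](C)(C)C
Why: Noyori ketalisation, driven irreversibly by silyl transfer to the carbonyl oxygen, protects the hindered ketone under aprotic conditions that leave the nitro group and the quaternary centre untouched.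

Step 6
Reactants: 11 (6R)-6-methyl-6-(1-nitropropan-2-yl)-1,4-dioxaspiro[4.4]nonane
Product: 13 2-[(6R)-6-methyl-1,4-dioxaspiro[4.4]nonan-6-yl]propanal, via sodium nitronate 12 (not isolated)
Conditions: NaOMe, MeOH, 0 °C; then O3, −78 °C; N2 purge
Reagents that add atoms: ozone, [O-][O+]=O
Why: Nef-type conversion by ozonolysis of the C=N bond of the primary nitronate gives the aldehyde under basic non-aqueous conditions that spare the ketal, and the epimerisable α-centre is of no consequence.

Step 7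
Reactants: 13 2-[(6R)-6-methyl-1,4-dioxaspiro[4.4]nonan-6-yl]propanal; 14 but-3-en-2-one
Product: 17 4-methyl-4-[(6R)-6-methyl-1,4-dioxaspiro[4.4]nonan-6-yl]cyclohex-2-en-1-one, via keto aldehyde 15 (not isolated), via ketol 16 (not isolated)
Conditions: KOH (cat.), EtOH/THF, 0 °C → rt; then KOH, EtOH, 70 °C
Reagents that add atoms: none
Why: Robinson annulation, in which intermolecular Michael addition of the fully substituted aldehyde enolate to the unhindered terminus of 14 builds the second quaternary carbon next to the first and aldol condensation of the methyl ketone onto the aldehyde closes the cyclohexenone, gives both epimers at the new quaternary carbon, which is harmless because step 8 makes the ring symmetric.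

Step 8
Reactants: 17 4-methyl-4-[(6R)-6-methyl-1,4-dioxaspiro[4.4]nonan-6-yl]cyclohex-2-en-1-one
Product: 18 4-methyl-4-[(6R)-6-methyl-1,4-dioxaspiro[4.4]nonan-6-yl]cyclohexan-1-one
Conditions: H2 (1 atm), Pd/C, EtOAc, rt
Reagents that add atoms: none
Why: Catalytic hydrogenation of the disubstituted enone alkene gives a cyclohexanone whose two ring arms are identical, so the ring quaternary carbon is no longer stereogenic and the two epimers converge.

Step 9
Reactants: 18 4-methyl-4-[(6R)-6-methyl-1,4-dioxaspiro[4.4]nonan-6-yl]cyclohexan-1-one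
Product: 19 trimethyl({(4S)-4-methyl-4-[(6R)-6-methyl-1,4-dioxaspiro[4.4]nonan-6-yl]cyclohex-1-en-1-yl}oxy)silane
Conditions: (R,R)-bis(1-phenylethyl)amine·HCl, n-BuLi (2 equiv), THF, −78 → 0 °C; then Me3SiCl and 18, −100 °C
Reagents that add atoms: chlorotrimethylsilane, C[Si](C)(C)Cl
Why: Group-selective deprotonation with a chiral lithium amide (Simpkins-type, internal silyl quench) removes the axial α-hydrogen of one arm of the chair that has the bulky spiro-ketal group equatorial and the methyl axial, which fixes the ring quaternary carbon as S (about 9:1), the minor arm isomer being a separable diastereomer.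

Step 10
Reactants: 19 trimethyl({(4S)-4-methyl-4-[(6R)-6-methyl-1,4-dioxaspiro[4.4]nonan-6-yl]cyclohex-1-en-1-yl}oxy)silane
Product: 22 (2S,4S)-2-hydroxy-4-methyl-4-[(6R)-6-methyl-1,4-dioxaspiro[4.4]nonan-6-yl]cyclohexan-1-one, via silyloxy epoxide 20 (not isolated), via silyloxy ketone 21 (not isolated)
Conditions: mCPBA, hexane/CH2Cl2, −20 → 0 °C; then citric acid (cat.), MeOH, rt
Reagents that add atoms: 3-chloroperoxybenzoic acid, OOC(=O)c1cccc(Cl)c1
Why: Rubottom oxidation, in which the peracid epoxidises the silyl enol ether on the face opposite the pseudo-axial homoallylic methyl, silyl migration opens the epoxide and mild methanolysis frees the equatorial hydroxyl, sets the carbinol centre as S and cis to the spiro-ketal substituent.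

Step 11
Reactants: 22 (2S,4S)-2-hydroxy-4-methyl-4-[(6R)-6-methyl-1,4-dioxaspiro[4.4]nonan-6-yl]cyclohexan-1-one
Product: 23 (2S,4S)-2-[(tert-butyldimethylsilyl)oxy]-4-methyl-4-[(6R)-6-methyl-1,4-dioxaspiro[4.4]nonan-6-yl]cyclohexan-1-one
Conditions: t-BuMe2SiCl, imidazole, DMF, rt; chromatography
Reagents that add atoms: tert-butylchlorodimethylsilane, CC(C)(C)[Si](C)(C)Cl
Why: Silyl ether protection of the secondary alcohol is routine, and chromatography here removes the minor diastereomers left from steps 4 and 9, which also raises the enantiomeric purity.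

Step 12
Reactants: 23 (2S,4S)-2-[(tert-butyldimethylsilyl)oxy]-4-methyl-4-[(6R)-6-methyl-1,4-dioxaspiro[4.4]nonan-6-yl]cyclohexan-1-one
Product: 25 (4S,6S)-6-[(tert-butyldimethylsilyl)oxy]-4-methyl-4-[(6R)-6-methyl-1,4-dioxaspiro[4.4]nonan-6-yl]cyclohex-1-en-1-yl trifluoromethanesulfonate, via potassium enolate 24 (not isolated)
Conditions: KN(SiMe3)2, THF, −78 °C; then PhNTf2, −78 → 0 °C
Reagents that add atoms: N-phenylbis(trifluoromethanesulfonimide), FC(F)(F)S(=O)(=O)N(c1ccccc1)S(=O)(=O)C(F)(F)F
Why: Regioselective enol triflate formation works because kinetic deprotonation at −78 °C occurs at the unhindered CH2 and not at the silyloxy-bearing CH, so O-triflation places the double bond on the arm away from the oxygen substituent.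

Step 13
Reactants: 25 (4S,6S)-6-[(tert-butyldimethylsilyl)oxy]-4-methyl-4-[(6R)-6-methyl-1,4-dioxaspiro[4.4]nonan-6-yl]cyclohex-1-en-1-yl trifluoromethanesulfonate
Product: 26 tert-butyl({(1S,5S)-2,5-dimethyl-5-[(6R)-6-methyl-1,4-dioxaspiro[4.4]nonan-6-yl]cyclohex-2-en-1-yl}oxy)dimethylsilane
Conditions: MeMgBr, Fe(acac)3 (5 mol%), THF/NMP, −30 → 0 °C
Reagents that add atoms: methylmagnesium bromide, C[Mg]Br
Why: Iron-catalysed Kumada-type cross-coupling of the alkenyl triflate replaces triflate by methyl without moving the double bond and tolerates the ketal and the silyl ether.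

Step 14
Reactants: 26 tert-butyl({(1S,5S)-2,5-dimethyl-5-[(6R)-6-methyl-1,4-dioxaspiro[4.4]nonan-6-yl]cyclohex-2-en-1-yl}oxy)dimethylsilane
Product: 27 (2R)-2-{(1S,5S)-5-[(tert-butyldimethylsilyl)oxy]-1,4-dimethylcyclohex-3-en-1-yl}-2-methylcyclopentan-1-one
Conditions: PPTS, acetone/H2O (9:1), 60 °C
Reagents that add atoms: water, O
Why: Mild acid-catalysed ketal hydrolysis frees the cyclopentanone while the secondary silyl ether, the trisubstituted alkene and the non-epimerisable quaternary centres are unaffected.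

Step 15
Reactants: 27 (2R)-2-{(1S,5S)-5-[(tert-butyldimethylsilyl)oxy]-1,4-dimethylcyclohex-3-en-1-yl}-2-methylcyclopentan-1-one
Product: 28 tert-butyl({(1S,5S)-2,5-dimethyl-5-[(1S)-1-methyl-2-methylidenecyclopentyl]cyclohex-2-en-1-yl}oxy)dimethylsilane
Conditions: Ph3PCH3Br, KOt-Bu, toluene, 90 °C
Reagents that add atoms: methyltriphenylphosphonium bromide, C[P+](c1ccccc1)(c1ccccc1)c1ccccc1.[Br-]
Why: Wittig methylenation with Ph3P=CH2 at elevated temperature converts the hindered cyclopentanone into the exocyclic alkene, and no stereocentre is at risk because the α-carbon is quaternary.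

Step 16
Reactants: 28 tert-butyl({(1S,5S)-2,5-dimethyl-5-[(1S)-1-methyl-2-methylidenecyclopentyl]cyclohex-2-en-1-yl}oxy)dimethylsilane
Product: 29 (1S,5S)-2,5-dimethyl-5-[(1S)-1-methyl-2-methylidenecyclopentyl]cyclohex-2-en-1-ol
Conditions: Bu4NF, THF, rt
Reagents that add atoms: none
Why: Fluoride-mediated desilylation frees the allylic alcohol without touching either alkene or the carbinol configuration.

Step 17
Reactants: 30 caffeic acid
Product: 32 (E)-3-[3,4-bis(tert-butyldimethylsilyloxy)phenyl]prop-2-enoic acid, via tris-silyl caffeate 31 (not isolated)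
Conditions: t-BuMe2SiCl (3.3 equiv), imidazole, DMF, rt; then AcOH/THF/H2O, rt
Reagents that add atoms: tert-butylchlorodimethylsilane, CC(C)(C)[Si](C)(C)Cl
Why: Exhaustive silylation followed by selective hydrolysis of the labile silyl ester leaves both phenols protected and the acid free for coupling, with the E alkene untouched.

Step 18
Reactants: 29 (1S,5S)-2,5-dimethyl-5-[(1S)-1-methyl-2-methylidenecyclopentyl]cyclohex-2-en-1-ol; 32 (E)-3-[3,4-bis(tert-butyldimethylsilyloxy)phenyl]prop-2-enoic acid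
Product: 33 (1S,5S)-2,5-dimethyl-5-[(1S)-1-methyl-2-methylidenecyclopentyl]cyclohex-2-en-1-yl (E)-3-[3,4-bis(tert-butyldimethylsilyloxy)phenyl]prop-2-enoate
Conditions: DCC, DMAP (cat.), CH2Cl2, 0 °C → rt
Reagents that add atoms: none
Why: Steglich esterification (carbodiimide activation with DMAP acyl transfer) acylates the secondary allylic alcohol on oxygen, so the carbinol configuration is retained.

Step 19
Reactants: 33 (1S,5S)-2,5-dimethyl-5-[(1S)-1-methyl-2-methylidenecyclopentyl]cyclohex-2-en-1-yl (E)-3-[3,4-bis(tert-butyldimethylsilyloxy)phenyl]prop-2-enoate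
Product: 34 (1S,5S)-2,5-dimethyl-5-[(1S)-1-methyl-2-methylidenecyclopentyl]cyclohex-2-en-1-yl (E)-3-(3,4-dihydroxyphenyl)prop-2-enoate
Conditions: Bu4NF, AcOH, THF, 0 °C
Reagents that add atoms: none
Why: Buffered fluoride desilylation cleaves the two aryl silyl ethers quickly while the allylic cinnamate ester and both alkenes survive, giving the target.

**Compound list**
1 | nitromethane | C[N+](=O)[O-] | starting material
2 | acetaldehyde | CC=O | starting material
3 | 1-nitropropan-2-ol (racemic) | CC(O)C[N+](=O)[O-] | intermediate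
4 | 1-nitropropan-2-yl methanesulfonate | CC(OS(C)(=O)=O)C[N+](=O)[O-] | intermediate
5 | (E)-1-nitroprop-1-ene | C/C=C/[N+](=O)[O-] | intermediate
6 | 2-methylcyclopentan-1-one (racemic) | CC1CCCC1=O | starting material
7 | (S)-1-phenylethan-1-amine | C[C@H](N)c1ccccc1 | starting material
8 | (1S)-N-(2-methylcyclopentylidene)-1-phenylethan-1-amine (ring CH and C=N geometry mixed) | C[C@H](N=C1CCCC1C)c1ccccc1 | intermediate
9 | (1S)-N-[(2R)-2-methyl-2-(1-nitropropan-2-yl)cyclopentylidene]-1-phenylethan-1-amine (side-chain CH mixed) | C[C@H](N=C1CCC[C@]1(C)C(C)C[N+](=O)[O-])c1ccccc1 | intermediate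
10 | (2R)-2-methyl-2-(1-nitropropan-2-yl)cyclopentan-1-one (side-chain CH mixed) | O=C1CCC[C@]1(C)C(C)C[N+](=O)[O-] | intermediate
11 | (6R)-6-methyl-6-(1-nitropropan-2-yl)-1,4-dioxaspiro[4.4]nonane | C1COC2(O1)CCC[C@]2(C)C(C)C[N+](=O)[O-] | intermediate
12 | sodium 2-[(6R)-6-methyl-1,4-dioxaspiro[4.4]nonan-6-yl]propane-1-nitronate | C1COC2(O1)CCC[C@]2(C)C(C)C=[N+]([O-])[O-].[Na+] | intermediate
13 | 2-[(6R)-6-methyl-1,4-dioxaspiro[4.4]nonan-6-yl]propanal (α-CH mixed) | C1COC2(O1)CCC[C@]2(C)C(C)C=O | intermediate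
14 | but-3-en-2-one (methyl vinyl ketone) | CC(=O)C=C | starting material
15 | 2-methyl-2-[(6R)-6-methyl-1,4-dioxaspiro[4.4]nonan-6-yl]-5-oxohexanal (both epimers at C-2) | C1COC2(O1)CCC[C@]2(C)C(C)(C=O)CCC(C)=O | intermediate
16 | 3-hydroxy-4-methyl-4-[(6R)-6-methyl-1,4-dioxaspiro[4.4]nonan-6-yl]cyclohexan-1-one (ring centres mixed) | C1COC2(O1)CCC[C@]2(C)C3(C)CCC(=O)CC3O | intermediate
17 | 4-methyl-4-[(6R)-6-methyl-1,4-dioxaspiro[4.4]nonan-6-yl]cyclohex-2-en-1-one (both epimers at C-4) | C1COC2(O1)CCC[C@]2(C)C3(C)CCC(=O)C=C3 | intermediate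
18 | 4-methyl-4-[(6R)-6-methyl-1,4-dioxaspiro[4.4]nonan-6-yl]cyclohexan-1-one | C1COC2(O1)CCC[C@]2(C)C3(C)CCC(=O)CC3 | intermediate
19 | trimethyl({(4S)-4-methyl-4-[(6R)-6-methyl-1,4-dioxaspiro[4.4]nonan-6-yl]cyclohex-1-en-1-yl}oxy)silane | C1COC2(O1)CCC[C@]2(C)[C@@]3(C)CCC(O[Si](C)(C)C)=CC3 | intermediate
20 | (1S,4S,6S)-4-methyl-4-[(6R)-6-methyl-1,4-dioxaspiro[4.4]nonan-6-yl]-1-(trimethylsilyloxy)-7-oxabicyclo[4.1.0]heptane (oxirane oxygen cis to the spiro-ketal group) | C1COC2(O1)CCC[C@]2(C)[C@@]3(C)CC[C@@]4(O[Si](C)(C)C)O[C@H]4C3 | intermediate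
21 | (2S,4S)-4-methyl-4-[(6R)-6-methyl-1,4-dioxaspiro[4.4]nonan-6-yl]-2-(trimethylsilyloxy)cyclohexan-1-one | C1COC2(O1)CCC[C@]2(C)[C@@]3(C)CCC(=O)[C@@H](O[Si](C)(C)C)C3 | intermediate
22 | (2S,4S)-2-hydroxy-4-methyl-4-[(6R)-6-methyl-1,4-dioxaspiro[4.4]nonan-6-yl]cyclohexan-1-one | C1COC2(O1)CCC[C@]2(C)[C@@]3(C)CCC(=O)[C@@H](O)C3 | intermediate
23 | (2S,4S)-2-[(tert-butyldimethylsilyl)oxy]-4-methyl-4-[(6R)-6-methyl-1,4-dioxaspiro[4.4]nonan-6-yl]cyclohexan-1-one | C1COC2(O1)CCC[C@]2(C)[C@@]3(C)CCC(=O)[C@@H](O[Si](C)(C)C(C)(C)C)C3 | intermediate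
24 | potassium (4S,6S)-6-[(tert-butyldimethylsilyl)oxy]-4-methyl-4-[(6R)-6-methyl-1,4-dioxaspiro[4.4]nonan-6-yl]cyclohex-1-en-1-olate | C1COC2(O1)CCC[C@]2(C)[C@@]3(C)CC=C([O-])[C@@H](O[Si](C)(C)C(C)(C)C)C3.[K+] | intermediate
25 | (4S,6S)-6-[(tert-butyldimethylsilyl)oxy]-4-methyl-4-[(6R)-6-methyl-1,4-dioxaspiro[4.4]nonan-6-yl]cyclohex-1-en-1-yl trifluoromethanesulfonate | C1COC2(O1)CCC[C@]2(C)[C@@]3(C)CC=C(OS(=O)(=O)C(F)(F)F)[C@@H](O[Si](C)(C)C(C)(C)C)C3 | intermediate
26 | tert-butyl({(1S,5S)-2,5-dimethyl-5-[(6R)-6-methyl-1,4-dioxaspiro[4.4]nonan-6-yl]cyclohex-2-en-1-yl}oxy)dimethylsilane | C1COC2(O1)CCC[C@]2(C)[C@@]3(C)CC=C(C)[C@@H](O[Si](C)(C)C(C)(C)C)C3 | intermediate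
27 | (2R)-2-{(1S,5S)-5-[(tert-butyldimethylsilyl)oxy]-1,4-dimethylcyclohex-3-en-1-yl}-2-methylcyclopentan-1-one | O=C1CCC[C@]1(C)[C@@]1(C)CC=C(C)[C@@H](O[Si](C)(C)C(C)(C)C)C1 | intermediate
28 | tert-butyl({(1S,5S)-2,5-dimethyl-5-[(1S)-1-methyl-2-methylidenecyclopentyl]cyclohex-2-en-1-yl}oxy)dimethylsilane | C=C1CCC[C@]1(C)[C@@]1(C)CC=C(C)[C@@H](O[Si](C)(C)C(C)(C)C)C1 | intermediate
29 | (1S,5S)-2,5-dimethyl-5-[(1S)-1-methyl-2-methylidenecyclopentyl]cyclohex-2-en-1-ol | C=C1CCC[C@]1(C)[C@@]1(C)CC=C(C)[C@@H](O)C1 | intermediate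
30 | caffeic acid, (E)-3-(3,4-dihydroxyphenyl)prop-2-enoic acid | OC(=O)/C=C/c1ccc(O)c(O)c1 | starting material
31 | tert-butyldimethylsilyl (E)-3-[3,4-bis(tert-butyldimethylsilyloxy)phenyl]prop-2-enoate | CC(C)(C)[Si](C)(C)OC(=O)/C=C/c1ccc(O[Si](C)(C)C(C)(C)C)c(O[Si](C)(C)C(C)(C)C)c1 | intermediate
32 | (E)-3-[3,4-bis(tert-butyldimethylsilyloxy)phenyl]prop-2-enoic acid | OC(=O)/C=C/c1ccc(O[Si](C)(C)C(C)(C)C)c(O[Si](C)(C)C(C)(C)C)c1 | intermediate
33 | (1S,5S)-2,5-dimethyl-5-[(1S)-1-methyl-2-methylidenecyclopentyl]cyclohex-2-en-1-yl (E)-3-[3,4-bis(tert-butyldimethylsilyloxy)phenyl]prop-2-enoate | C=C1CCC[C@]1(C)[C@@]1(C)CC=C(C)[C@@H](OC(=O)/C=C/c2ccc(O[Si](C)(C)C(C)(C)C)c(O[Si](C)(C)C(C)(C)C)c2)C1 | intermediate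
34 | (1S,5S)-2,5-dimethyl-5-[(1S)-1-methyl-2-methylidenecyclopentyl]cyclohex-2-en-1-yl (E)-3-(3,4-dihydroxyphenyl)prop-2-enoate | C=C1CCC[C@]1(C)[C@@]1(C)CC=C(C)[C@@H](OC(=O)/C=C/c2ccc(O)c(O)c2)C1 | target

**Step count and risks**

Total step count: 19. Longest linear sequence: 17 steps (1, 2, 4 to 16, 18, 19).

The three steps most likely to fail:

Step 7 (Robinson annulation). The Michael addition must create a quaternary carbon directly next to an existing one, and methyl vinyl ketone can polymerise under base before the hindered enolate reacts. The fallback sets out from aldehyde 13. It is condensed with pyrrolidine to the enamine 1-{2-[(6R)-6-methyl-1,4-dioxaspiro[4.4]nonan-6-yl]prop-1-en-1-yl}pyrrolidine F1. Under neutral conditions F1 reacts with 14 as the electron-rich partner of a hetero-Diels–Alder reaction (Stork enamine annulation, no enolate involved) to give the aminal 3,6-dimethyl-3-[(6R)-6-methyl-1,4-dioxaspiro[4.4]nonan-6-yl]-2-(pyrrolidin-1-yl)-3,4-dihydro-2H-pyran F2. Buffered hydrolysis (aq AcOH/NaOAc) opens F2 to keto aldehyde 15, where the route is rejoined; 15 closes to 17 as before.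

Step 9 (chiral-base desymmetrisation). The arm selectivity rests on analogy, and the existing stereocentre next to the ring may reinforce or oppose the base. The fallback sets out from ketone 18 and replaces deprotonation by enamine organocatalysis. D-Proline-catalysed α-aminoxylation with nitrosobenzene installs the oxygen and selects the arm in one operation, giving (2S,4S)-2-(anilinooxy)-4-methyl-4-[(6R)-6-methyl-1,4-dioxaspiro[4.4]nonan-6-yl]cyclohexan-1-one F3. Hydrogenolysis of the N–O bond (H2, Pd/C, MeOH) returns to the route at hydroxy ketone 22, bypassing 19 to 21.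

Step 15 (Wittig methylenation). The carbonyl is flanked by two contiguous quaternary carbons, and the basic ylide may only enolise it. The fallback sets out from ketone 27 and uses a two-stage Peterson olefination. The small, weakly basic reagent Me3SiCH2Li/CeCl3 (THF, −78 °C) adds to the carbonyl to give the β-hydroxysilane (2R)-2-{(1S,5S)-5-[(tert-butyldimethylsilyl)oxy]-1,4-dimethylcyclohex-3-en-1-yl}-2-methyl-1-[(trimethylsilyl)methyl]cyclopentan-1-ol F4 (carbinol centre mixed). KH in THF then triggers syn-elimination, and the route is rejoined at 28.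

Further compounds
F1 | step 7 | 1-{2-[(6R)-6-methyl-1,4-dioxaspiro[4.4]nonan-6-yl]prop-1-en-1-yl}pyrrolidine | C1COC2(O1)CCC[C@]2(C)C(C)=CN3CCCC3
F2 | step 7 | 3,6-dimethyl-3-[(6R)-6-methyl-1,4-dioxaspiro[4.4]nonan-6-yl]-2-(pyrrolidin-1-yl)-3,4-dihydro-2H-pyran | C1COC2(O1)CCC[C@]2(C)C3(C)CC=C(C)OC3N4CCCC4
F3 | step 9 | (2S,4S)-2-(anilinooxy)-4-methyl-4-[(6R)-6-methyl-1,4-dioxaspiro[4.4]nonan-6-yl]cyclohexan-1-one | C1COC2(O1)CCC[C@]2(C)[C@@]3(C)CCC(=O)[C@@H](ONc4ccccc4)C3
F4 | step 15 | (2R)-2-{(1S,5S)-5-[(tert-butyldimethylsilyl)oxy]-1,4-dimethylcyclohex-3-en-1-yl}-2-methyl-1-[(trimethylsilyl)methyl]cyclopentan-1-ol | C[Si](C)(C)CC1(O)CCC[C@]1(C)[C@@]1(C)CC=C(C)[C@@H](O[Si](C)(C)C(C)(C)C)C1
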